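Ring B is built on the ether oxygen instead of being coupled to it. Ring B is a para-phenylene whose C4 carries the diaryl ether oxygen and whose C1 carries the first carbon of the bridge to ring A. This 1,4-pattern maps onto an oxygen-substituted alkyne and the C5 ester of a 2-pyrone. Heating methyl coumalate with the ethynyl ether of the ring C phenol (rings C and D already joined as a saturated, fully O-methylated bibenzyl) should give a [4+2] adduct that expels CO2, forging two C–C bonds and delivering the methyl 4-aryloxybenzoate in one operation. Ester-to-aldehyde adjustment, Wittig olefination, hydrogenation and BBr3 demethylation finish.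

Key step: step 5

Remark: the Wittig products 4 and 19 should form as E/Z mixtures (E isomers drawn) that converge on hydrogenation, and the transient lactone 13 is racemic (one enantiomer drawn).

Step 1
Reactants: 1 3-(benzyloxy)-4-methoxybenzaldehyde (O-benzylisovanillin); 2 (2,3-dimethoxybenzyl)triphenylphosphonium bromide
Product: 4 2-(benzyloxy)-4-[2-(2,3-dimethoxyphenyl)ethenyl]-1-methoxybenzene (E/Z mixture; E isomer drawn), via phosphonium ylide 3 (not isolated)
Conditions: KOt-Bu (1.2 equiv), THF, 0 °C to rt
Reagents that add atoms: none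
Why: Wittig olefination of an aromatic aldehyde with a semi-stabilised benzylic ylide; the benzyl ether keeps the ring C oxygen non-acidic so one equivalent of base suffices, and the alkene geometry is irrelevant because step 2 saturates it.

Step 2
Reactants: 4 2-(benzyloxy)-4-[2-(2,3-dimethoxyphenyl)ethenyl]-1-methoxybenzene
Product: 5 5-[2-(2,3-dimethoxyphenyl)ethyl]-2-methoxyphenol
Conditions: H2 (1 atm), 10% Pd/C, EtOAc–EtOH, rt
Reagents that add atoms: none
Why: Catalytic hydrogenation saturates the stilbene C=C and hydrogenolysis cleaves the benzyl aryl ether in the same operation, while the aryl methyl ethers are inert.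

Step 3
Reactants: 5 5-[2-(2,3-dimethoxyphenyl)ethyl]-2-methoxyphenol; 6 trichloroethylene
Product: 8 2-[(E)-1,2-dichloroethenoxy]-4-[2-(2,3-dimethoxyphenyl)ethyl]-1-methoxybenzene, via dichloroacetylene 7 (not isolated)
Conditions: K2CO3 (2 equiv), DMF, 70 °C, closed vessel
Reagents that add atoms: none
Why: Base-mediated O-vinylation of a phenol with trichloroethylene (elimination to dichloroacetylene, then anti addition of phenoxide and a proton) is the standard entry to aryl (E)-1,2-dichlorovinyl ethers; the E geometry follows from the anti addition and has no consequence later.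

Step 4
Reactants: 8 2-[(E)-1,2-dichloroethenoxy]-4-[2-(2,3-dimethoxyphenyl)ethyl]-1-methoxybenzene
Product: 11 4-[2-(2,3-dimethoxyphenyl)ethyl]-2-(ethynyloxy)-1-methoxybenzene, via chloroethynyl ether 9 (not isolated), via lithium acetylide 10 (not isolated)
Conditions: n-BuLi (2.5 equiv), THF, −78 to −40 °C; then H2O, −78 °C; cold neutral work-up, used at once
Reagents that add atoms: none
Why: Known ynol ether synthesis from a 1,2-dichlorovinyl ether, in which n-BuLi effects dehydrochlorination to chloroalkyne 9 and chlorine–lithium exchange to acetylide 10, which water protonates; the substrate carries no OH group, alkene or benzyl ether, so nothing else should respond to n-BuLi at −78 °C.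

Step 5
Reactants: 11 4-[2-(2,3-dimethoxyphenyl)ethyl]-2-(ethynyloxy)-1-methoxybenzene; 12 methyl coumalate (methyl 2-oxo-2H-pyran-5-carboxylate)
Product: 14 methyl 4-[5-[2-(2,3-dimethoxyphenyl)ethyl]-2-methoxyphenoxy]benzoate, via bridged lactone 13 (not isolated)
Conditions: 12 (2 equiv), PhMe, 100 °C, sealed tube, Ar
Reagents that add atoms: none
Why: The electron-poor 2-pyrone 12 serves as the diene (C3 to C6) and the electron-rich ynol ether 11 as the dienophile in an inverse-electron-demand Diels–Alder reaction, and the resulting 2-oxabicyclo[2.2.2]octadienone 13 loses CO2 by retro-[4+2] to give the arene. The closest known reaction type is the pyrone–alkyne Diels–Alder/decarboxylation benzannulation, established for methyl coumalate with electron-rich alkenes and alkynes. Ring B is closed by intermolecular [4+2] cycloaddition (bonds alkyne CH–C6 and alkyne C(OAr)–C3) followed by cycloreversion, so its six carbons are C3–C6 of the pyrone plus the two alkyne carbons. No stereocentre is created in 14, because the two bridgehead centres of 13 are erased on aromatisation. The step needs regioselectivity, which matched polarity should secure: the nucleophilic terminal alkyne carbon (β to oxygen) bonds to C6, the most electrophilic pyrone carbon, which places the aryloxy carbon on C3 and hence para to the ester. It also needs chemoselectivity, which should hold because the ynol ether is far more electron-rich than the anisole rings and the saturated bibenzyl offers no other π bond as dienophile.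

Step 6
Reactants: 14 methyl 4-[5-[2-(2,3-dimethoxyphenyl)ethyl]-2-methoxyphenoxy]benzoate
Product: 15 [4-[5-[2-(2,3-dimethoxyphenyl)ethyl]-2-methoxyphenoxy]phenyl]methanol
Conditions: LiAlH4 (1.0 equiv), THF, 0 °C to rt; aqueous NaOH work-up
Reagents that add atoms: none
Why: Hydride reduction of a methyl benzoate to the benzyl alcohol, with diaryl and aryl methyl ethers inert to LiAlH4.

Step 7
Reactants: 15 [4-[5-[2-(2,3-dimethoxyphenyl)ethyl]-2-methoxyphenoxy]phenyl]methanol
Product: 16 4-[5-[2-(2,3-dimethoxyphenyl)ethyl]-2-methoxyphenoxy]benzaldehyde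
Conditions: activated MnO2 (10 equiv), CH2Cl2, rt
Reagents that add atoms: none
Why: Activated MnO2 oxidises benzylic alcohols selectively and stops at the aldehyde, leaving the bibenzyl CH2 groups untouched.

Step 8
Reactants: 16 4-[5-[2-(2,3-dimethoxyphenyl)ethyl]-2-methoxyphenoxy]benzaldehyde; 17 (3-methoxybenzyl)triphenylphosphonium chloride
Product: 19 4-[2-(2,3-dimethoxyphenyl)ethyl]-1-methoxy-2-[4-[2-(3-methoxyphenyl)ethenyl]phenoxy]benzene (E/Z mixture; E isomer drawn), via phosphonium ylide 18 (not isolated)
Conditions: KOt-Bu (1.3 equiv), THF, 0 °C to rt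
Reagents that add atoms: none
Why: Wittig olefination of an aryl aldehyde with a semi-stabilised benzylic ylide installs ring A and both bridge carbons; the E/Z ratio is immaterial because the alkene is hydrogenated next.

Step 9
Reactants: 19 4-[2-(2,3-dimethoxyphenyl)ethyl]-1-methoxy-2-[4-[2-(3-methoxyphenyl)ethenyl]phenoxy]benzene
Product: 20 4-[2-(2,3-dimethoxyphenyl)ethyl]-1-methoxy-2-[4-[2-(3-methoxyphenyl)ethyl]phenoxy]benzene
Conditions: H2 (1 atm), 10% Pd/C, EtOAc, rt
Reagents that add atoms: none
Why: Catalytic hydrogenation of the stilbene C=C; the diaryl ether and methyl ethers are stable to these conditions.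

Step 10
Reactants: 20 4-[2-(2,3-dimethoxyphenyl)ethyl]-1-methoxy-2-[4-[2-(3-methoxyphenyl)ethyl]phenoxy]benzene
Product: 21 3-[2-[4-hydroxy-3-[4-[2-(3-hydroxyphenyl)ethyl]phenoxy]phenyl]ethyl]benzene-1,2-diol (target)
Conditions: BBr3 (8 equiv), CH2Cl2, −78 °C to rt; then ice/H2O, under Ar
Reagents that add atoms: none
Why: Lewis-acid demethylation of the four aryl methyl ethers with BBr3; the diaryl ether has no sp3 carbon for bromide to attack and should survive.

Compound list
1 | 3-(benzyloxy)-4-methoxybenzaldehyde | COc1ccc(C=O)cc1OCc1ccccc1 | starting material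
2 | (2,3-dimethoxybenzyl)triphenylphosphonium bromide | COc1cccc(C[P+](c2ccccc2)(c2ccccc2)c2ccccc2)c1OC.[Br-] | starting material
3 | (2,3-dimethoxybenzylidene)triphenylphosphorane | COc1cccc(C=P(c2ccccc2)(c2ccccc2)c2ccccc2)c1OC | intermediate
4 | 2-(benzyloxy)-4-[2-(2,3-dimethoxyphenyl)ethenyl]-1-methoxybenzene (E/Z mixture; E drawn) | COc1ccc(/C=C/c2cccc(OC)c2OC)cc1OCc1ccccc1 | intermediate
5 | 5-[2-(2,3-dimethoxyphenyl)ethyl]-2-methoxyphenol | COc1ccc(CCc2cccc(OC)c2OC)cc1O | intermediate
6 | trichloroethylene | ClC=C(Cl)Cl | starting material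
7 | dichloroacetylene | ClC#CCl | intermediate
8 | 2-[(E)-1,2-dichloroethenoxy]-4-[2-(2,3-dimethoxyphenyl)ethyl]-1-methoxybenzene | Cl/C=C(/Cl)Oc1cc(CCc2cccc(OC)c2OC)ccc1OC | intermediate
9 | 2-(chloroethynyloxy)-4-[2-(2,3-dimethoxyphenyl)ethyl]-1-methoxybenzene | ClC#COc1cc(CCc2cccc(OC)c2OC)ccc1OC | intermediate
10 | lithium 2-[5-[2-(2,3-dimethoxyphenyl)ethyl]-2-methoxyphenoxy]ethynide | [Li]C#COc1cc(CCc2cccc(OC)c2OC)ccc1OC | intermediate
11 | 4-[2-(2,3-dimethoxyphenyl)ethyl]-2-(ethynyloxy)-1-methoxybenzene | C#COc1cc(CCc2cccc(OC)c2OC)ccc1OC | intermediate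
12 | methyl coumalate (methyl 2-oxo-2H-pyran-5-carboxylate) | COC(=O)C1=COC(=O)C=C1 | starting material
13 | methyl 8-[5-[2-(2,3-dimethoxyphenyl)ethyl]-2-methoxyphenoxy]-3-oxo-2-oxabicyclo[2.2.2]octa-5,7-diene-6-carboxylate (racemic; one enantiomer drawn) | O=C1O[C@@H]2C=C(Oc3cc(CCc4cccc(OC)c4OC)ccc3OC)[C@H]1C=C2C(=O)OC | intermediate
14 | methyl 4-[5-[2-(2,3-dimethoxyphenyl)ethyl]-2-methoxyphenoxy]benzoate | COC(=O)c1ccc(Oc2cc(CCc3cccc(OC)c3OC)ccc2OC)cc1 | intermediate
15 | [4-[5-[2-(2,3-dimethoxyphenyl)ethyl]-2-methoxyphenoxy]phenyl]methanol | OCc1ccc(Oc2cc(CCc3cccc(OC)c3OC)ccc2OC)cc1 | intermediate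
16 | 4-[5-[2-(2,3-dimethoxyphenyl)ethyl]-2-methoxyphenoxy]benzaldehyde | O=Cc1ccc(Oc2cc(CCc3cccc(OC)c3OC)ccc2OC)cc1 | intermediate
17 | (3-methoxybenzyl)triphenylphosphonium chloride | COc1cccc(C[P+](c2ccccc2)(c2ccccc2)c2ccccc2)c1.[Cl-] | starting material
18 | (3-methoxybenzylidene)triphenylphosphorane | COc1cccc(C=P(c2ccccc2)(c2ccccc2)c2ccccc2)c1 | intermediate
19 | 4-[2-(2,3-dimethoxyphenyl)ethyl]-1-methoxy-2-[4-[2-(3-methoxyphenyl)ethenyl]phenoxy]benzene (E/Z mixture; E drawn) | COc1cccc(/C=C/c2ccc(Oc3cc(CCc4cccc(OC)c4OC)ccc3OC)cc2)c1 | intermediate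
20 | 4-[2-(2,3-dimethoxyphenyl)ethyl]-1-methoxy-2-[4-[2-(3-methoxyphenyl)ethyl]phenoxy]benzene | COc1cccc(CCc2ccc(Oc3cc(CCc4cccc(OC)c4OC)ccc3OC)cc2)c1 | intermediate
21 | 3-[2-[4-hydroxy-3-[4-[2-(3-hydroxyphenyl)ethyl]phenoxy]phenyl]ethyl]benzene-1,2-diol | Oc1cccc(CCc2ccc(Oc3cc(CCc4cccc(O)c4O)ccc3O)cc2)c1 | target

Total steps: 10. Longest linear sequence: 10 steps (1 to 21).

Steps most likely to fail

Step 5. Thermal oligomerisation or adventitious hydration of the ynol ether may outrun the cycloaddition. Addition in the reversed orientation would erode the para regiocontrol, and self-condensation of the pyrone could consume the diene. The fallback forms the diaryl ether by nucleophilic aromatic substitution. It sets out from phenol 5, which with 4-fluorobenzaldehyde (K2CO3, DMF, 140 °C) should give aldehyde 16 directly. The route is rejoined at 16 and steps 3 to 7 are bypassed. New compounds on this detour: none (F0).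

Step 4. The terminal ynol ether may be lost during work-up and concentration through hydration to the aryl acetate or through oligomerisation; competing ring lithiation is a lesser concern. The fallback sets out from 8 and generates acetylide 10 as before. Instead of water, Me3SiCl at −78 °C traps it as the C-silylated ynol ether [2-[5-[2-(2,3-dimethoxyphenyl)ethyl]-2-methoxyphenoxy]ethynyl]trimethylsilane F1. As a capped alkyne, this should tolerate chromatography and storage. Brief treatment with n-Bu4NF in THF at −20 °C immediately before the cycloaddition would release 11, where the route is rejoined.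

Step 3. Phenoxide capture of the volatile dichloroacetylene may be incomplete, leaving phenol behind, or a second phenoxide may add to the product. The fallback reaches the ynol ether without trichloroethylene and sets out from 5:
- Copper-mediated O-vinylation (Cu(OAc)2, 2,4,6-trivinylcyclotriboroxane–pyridine complex, pyridine, CH2Cl2, rt, air) would give the aryl vinyl ether 2-(ethenyloxy)-4-[2-(2,3-dimethoxyphenyl)ethyl]-1-methoxybenzene F2.
- Br2 (1.0 equiv, CH2Cl2, −78 °C) should add to the far more nucleophilic enol ether double bond to give racemic 2-(1,2-dibromoethoxy)-4-[2-(2,3-dimethoxyphenyl)ethyl]-1-methoxybenzene F3.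
- Double dehydrobromination with excess LDA (THF, −78 to 0 °C), then water, would give 11 by way of acetylide 10, where the route is rejoined.

Further compounds
F0 | step 5 | none | none
F1 | step 4 | [2-[5-[2-(2,3-dimethoxyphenyl)ethyl]-2-methoxyphenoxy]ethynyl]trimethylsilane | C[Si](C)(C)C#COc1cc(CCc2cccc(OC)c2OC)ccc1OC
F2 | step 3 | 2-(ethenyloxy)-4-[2-(2,3-dimethoxyphenyl)ethyl]-1-methoxybenzene | C=COc1cc(CCc2cccc(OC)c2OC)ccc1OC
F3 | step 3 | 2-(1,2-dibromoethoxy)-4-[2-(2,3-dimethoxyphenyl)ethyl]-1-methoxybenzene (racemic) | BrCC(Br)Oc1cc(CCc2cccc(OC)c2OC)ccc1OC
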